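**Plan**

- Retrosynthesis: O2'–Si is cut first. Next, in one operation, the C8–CH2 bond of the prenyl group (ring A) and the C5'–CH bond of the pyran (ring B) are cut, which returns both C5 units to ethers on O7 and O4'. Then the C2–C1' bond is cut, and last the two O–CMe2 ether bonds.
- Enabling feature: C8 is ortho to O7 on ring A and C5' is ortho to O4' on ring B, so each C5 unit can move from its own phenolic oxygen to the neighbouring carbon by a [3,3] shift.
- Forward: rings A and C enter as a chromone (1 → 4) and ring B as a boronic acid (5 → 12). Conjugate arylation joins C2–C1' and gives the flavanone. One heating then places the prenyl group on C8 and closes the pyran on ring B, and desilylation gives the target.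
- Stereochemistry: C2 (S) is the only stereocentre. It is set by the chiral rhodium diphosphine catalyst in step 7 and afterwards meets only neutral or buffered conditions.

Key step: step 9

Assumption: the (S) antipode of the biaryl diphosphine is taken to deliver the aryl group to the Re face of chromone C2 (2S product), as (S)-biaryl diphosphine rhodium catalysts do with cyclic enones. If a trial with phenylboronic acid shows the opposite sense, the (R) ligand is used and nothing else changes.

**Route**

Step 1
Reactants: 1 7-hydroxychromone; 2 3-chloro-3-methylbut-1-yne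
Product: 3 7-(2-methylbut-3-yn-2-yloxy)-4H-chromen-4-one
Conditions: CuCl2·2H2O (1 mol%), DBU, MeCN, 0 °C
Reagents that add atoms: none
Why: Copper-catalysed O-propargylation of a phenol with a tertiary propargylic chloride is the standard entry to aryl 1,1-dimethylpropargyl ethers, works well with acidic phenols such as this vinylogous acid, and should leave the chromone ring untouched by the hindered amidine base at 0 °C.

Step 2
Reactants: 3 7-(2-methylbut-3-yn-2-yloxy)-4H-chromen-4-one
Product: 4 7-(2-methylbut-3-en-2-yloxy)-4H-chromen-4-one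
Conditions: H2 (1 atm), Pd/CaCO3 (Pb(OAc)2-poisoned), quinoline, EtOAc, 20 °C
Reagents that add atoms: none
Why: Lindlar semihydrogenation should stop at the terminal alkene and spare the conjugated C2=C3 bond of the chromone, the usual way to turn a dimethylpropargyl aryl ether into the dimethylallyl ether.

Step 3
Reactants: 5 4-bromoresorcinol; 2 3-chloro-3-methylbut-1-yne
Product: 6 2-bromo-5-(2-methylbut-3-yn-2-yloxy)phenol
Conditions: CuCl2·2H2O (1 mol%), DBU (2.2 equiv), MeCN, −10 to 0 °C, slow addition of 2 (0.9 equiv)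
Reagents that add atoms: none
Why: The same copper-catalysed propargylation should favour the hydroxyl para to bromine, because with both hydroxyls deprotonated that phenoxide is the more basic and the unshielded one, whereas the oxygen next to bromine is hindered towards the tertiary electrophile; a deficit of chloride limits bis-alkylation.

Step 4
Reactants: 6 2-bromo-5-(2-methylbut-3-yn-2-yloxy)phenol
Product: 7 [2-bromo-5-(2-methylbut-3-yn-2-yloxy)phenoxy](tert-butyl)dimethylsilane
Conditions: TBSCl, imidazole, DMF, 20 °C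
Reagents that add atoms: tert-butyldimethylsilyl chloride, CC(C)(C)[Si](C)(C)Cl
Why: Imidazole-promoted silylation of a phenol is routine and installs the bulky group that later shields C3' of ring B.

Step 5
Reactants: 7 [2-bromo-5-(2-methylbut-3-yn-2-yloxy)phenoxy](tert-butyl)dimethylsilane
Product: 9 tert-butyl{2-bromo-5-[2-methyl-4-(trimethylsilyl)but-3-yn-2-yloxy]phenoxy}dimethylsilane, via lithium acetylide 8 (not isolated)
Conditions: LiN(iPr)2 (1.05 equiv), THF, −78 °C; then TMSCl, −78 to 0 °C
Reagents that add atoms: trimethylsilyl chloride, C[Si](C)(C)Cl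
Why: The amide base removes the acetylenic proton (far more acidic than any aryl C–H and no halogen–metal exchange with an amide) to give acetylide 8, whose C-silylation masks the alkyne against the organolithium and rhodium steps that follow.

Step 6
Reactants: 9 tert-butyl{2-bromo-5-[2-methyl-4-(trimethylsilyl)but-3-yn-2-yloxy]phenoxy}dimethylsilane
Product: 12 {2-(tert-butyldimethylsilyloxy)-4-[2-methyl-4-(trimethylsilyl)but-3-yn-2-yloxy]phenyl}boronic acid, via aryllithium 10 (not isolated), via lithium aryltriisopropoxyborate 11 (not isolated)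
Conditions: B(OiPr)3, n-BuLi, THF/toluene, −78 °C (in situ quench); then 1 M HCl to pH 5, 0 °C
Reagents that add atoms: triisopropyl borate, CC(C)OB(OC(C)C)OC(C)C; water, O
Why: Bromine–lithium exchange with the borate already present traps aryllithium 10 as borate 11 before an oxygen-to-carbon silyl shift can occur, and mild hydrolysis gives the boronic acid, the standard lithiation–borylation sequence.

Step 7
Reactants: 4 7-(2-methylbut-3-en-2-yloxy)-4H-chromen-4-one; 12 {2-(tert-butyldimethylsilyloxy)-4-[2-methyl-4-(trimethylsilyl)but-3-yn-2-yloxy]phenyl}boronic acid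
Product: 13 (2S)-2-{2-(tert-butyldimethylsilyloxy)-4-[2-methyl-4-(trimethylsilyl)but-3-yn-2-yloxy]phenyl}-7-(2-methylbut-3-en-2-yloxy)chroman-4-one
Conditions: [Rh(OH)((S)-MeO-F12-BIPHEP)]2 (1.5 mol%), 12 (2.5 equiv), CH2Cl2/H2O 10:1, 25 °C
Reagents that add atoms: none
Why: In this rhodium-catalysed asymmetric 1,4-addition of an arylboronic acid to a chromone (Hayashi–Miyaura type), the aryl–rhodium species held by the C2-symmetric electron-poor diphosphine should insert the C2=C3 bond from the Re face of C2 and so set the 2S centre, while the base-free medium avoids retro-oxa-Michael racemisation and the silylated alkyne and hindered terminal alkene are poor insertion partners.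

Step 8
Reactants: 13 (2S)-2-{2-(tert-butyldimethylsilyloxy)-4-[2-methyl-4-(trimethylsilyl)but-3-yn-2-yloxy]phenyl}-7-(2-methylbut-3-en-2-yloxy)chroman-4-one
Product: 14 (2S)-2-[2-(tert-butyldimethylsilyloxy)-4-(2-methylbut-3-yn-2-yloxy)phenyl]-7-(2-methylbut-3-en-2-yloxy)chroman-4-one
Conditions: AgNO3 (0.2 equiv), 2,6-lutidine, acetone/H2O 10:1, 20 °C, dark
Reagents that add atoms: none
Why: Silver-catalysed protodesilylation cleaves the C(sp)–SiMe3 bond in neutral aqueous medium and should spare the aryl silyl ether, both tertiary ethers and the base-sensitive C2 centre, freeing the terminal alkyne needed for the cascade.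

Step 9
Reactants: 14 (2S)-2-[2-(tert-butyldimethylsilyloxy)-4-(2-methylbut-3-yn-2-yloxy)phenyl]-7-(2-methylbut-3-en-2-yloxy)chroman-4-one
Product: 20 (2S)-2-[7-(tert-butyldimethylsilyloxy)-2,2-dimethyl-2H-chromen-6-yl]-7-hydroxy-8-(3-methylbut-2-en-1-yl)chroman-4-one, via ring A C8 dienone 15 (not isolated), via 8-prenyl-7-phenol propargyl ether 16 (not isolated), via ring B C5' allenyl dienone 17 (not isolated), via allenyl phenol 18 (not isolated), via ortho-quinone methide 19 (not isolated)
Conditions: PhNEt2 (degassed), 130 °C, then 165 °C, Ar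
Reagents that add atoms: none
Why: Heating should first trigger the aromatic Claisen rearrangement of the 1,1-dimethylallyl ether through a chair [3,3] transition state to dienone 15, which tautomerises to phenol 16; at the higher temperature the 1,1-dimethylpropargyl ether undergoes its own [3,3] shift to allenyl dienone 17, whose enol 18 passes by a 1,5-hydrogen shift into the (Z)-ortho-quinone methide 19. The closest known reactions are the thermal rearrangement of aryl 1,1-dimethylallyl ethers to ortho-prenylphenols and the thermal conversion of aryl 1,1-dimethylpropargyl ethers into 2,2-dimethyl-2H-chromenes, here run one after the other in the same flask. The only ring formed, the pyran on ring B, closes by thermal disrotatory oxa-6π electrocyclisation of 19, which makes the O4'–CMe2 bond and restores the aromaticity of ring B. No stereocentre is created, since the sp3 carbons of 15 and 17 vanish on tautomerisation, and C2 is a spectator that the neutral, weakly basic amine solvent should protect from ring opening. Regioselectivity is the requirement: on ring A the vinylogous-ester conjugation O1–C8a=C4a–C4=O fixes the C7=C8 double bond, so the allyl group should migrate to C8 and not C6, as it does in 7-allyloxycoumarins and 4-O-allylresacetophenones. On ring B the silyloxy group at C2' crowds C3' and, as a meta donor, also favours the position para to itself, so the propargyl unit should go to C5'.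

Step 10
Reactants: 20 (2S)-2-[7-(tert-butyldimethylsilyloxy)-2,2-dimethyl-2H-chromen-6-yl]-7-hydroxy-8-(3-methylbut-2-en-1-yl)chroman-4-one
Product: 21 (2S)-7-hydroxy-2-(7-hydroxy-2,2-dimethyl-2H-chromen-6-yl)-8-(3-methylbut-2-en-1-yl)chroman-4-one
Conditions: Bu4NF, AcOH (1:1), THF, 0 °C
Reagents that add atoms: none
Why: Acetic acid-buffered fluoride cleaves the aryl silyl ether without leaving free phenoxide in solution, so neither retro-oxa-Michael opening at C2 nor acid-induced cyclisation of the prenyl phenol or the chromene should occur.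

**Compound list**

1 | 7-hydroxy-4H-chromen-4-one (7-hydroxychromone) | O=c1ccoc2cc(O)ccc12 | starting material
2 | 3-chloro-3-methylbut-1-yne | C#CC(C)(C)Cl | starting material
3 | 7-(2-methylbut-3-yn-2-yloxy)-4H-chromen-4-one | C#CC(C)(C)Oc1ccc2c(c1)occc2=O | intermediate
4 | 7-(2-methylbut-3-en-2-yloxy)-4H-chromen-4-one | C=CC(C)(C)Oc1ccc2c(c1)occc2=O | intermediate
5 | 4-bromobenzene-1,3-diol (4-bromoresorcinol) | Oc1ccc(Br)c(O)c1 | starting material
6 | 2-bromo-5-(2-methylbut-3-yn-2-yloxy)phenol | C#CC(C)(C)Oc1ccc(Br)c(O)c1 | intermediate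
7 | [2-bromo-5-(2-methylbut-3-yn-2-yloxy)phenoxy](tert-butyl)dimethylsilane | C#CC(C)(C)Oc1ccc(Br)c(O[Si](C)(C)C(C)(C)C)c1 | intermediate
8 | lithium acetylide of 7 (transient, step 5) | [Li]C#CC(C)(C)Oc1ccc(Br)c(O[Si](C)(C)C(C)(C)C)c1 | intermediate
9 | tert-butyl{2-bromo-5-[2-methyl-4-(trimethylsilyl)but-3-yn-2-yloxy]phenoxy}dimethylsilane | C[Si](C)(C)C#CC(C)(C)Oc1ccc(Br)c(O[Si](C)(C)C(C)(C)C)c1 | intermediate
10 | aryllithium from 9, lithium in place of bromine (transient, step 6) | [Li]c1ccc(OC(C)(C)C#C[Si](C)(C)C)cc1O[Si](C)(C)C(C)(C)C | intermediate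
11 | lithium aryltriisopropoxyborate from 10 (transient, step 6) | [Li+].CC(C)O[B-](OC(C)C)(OC(C)C)c1ccc(OC(C)(C)C#C[Si](C)(C)C)cc1O[Si](C)(C)C(C)(C)C | intermediate
12 | {2-(tert-butyldimethylsilyloxy)-4-[2-methyl-4-(trimethylsilyl)but-3-yn-2-yloxy]phenyl}boronic acid | OB(O)c1ccc(OC(C)(C)C#C[Si](C)(C)C)cc1O[Si](C)(C)C(C)(C)C | intermediate
13 | (2S)-2-{2-(tert-butyldimethylsilyloxy)-4-[2-methyl-4-(trimethylsilyl)but-3-yn-2-yloxy]phenyl}-7-(2-methylbut-3-en-2-yloxy)chroman-4-one | C=CC(C)(C)Oc1ccc2c(c1)O[C@H](c1ccc(OC(C)(C)C#C[Si](C)(C)C)cc1O[Si](C)(C)C(C)(C)C)CC2=O | intermediate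
14 | (2S)-2-[2-(tert-butyldimethylsilyloxy)-4-(2-methylbut-3-yn-2-yloxy)phenyl]-7-(2-methylbut-3-en-2-yloxy)chroman-4-one | C=CC(C)(C)Oc1ccc2c(c1)O[C@H](c1ccc(OC(C)(C)C#C)cc1O[Si](C)(C)C(C)(C)C)CC2=O | intermediate
15 | ring A C8 dienone: (2S)-2-[2-(tert-butyldimethylsilyloxy)-4-(2-methylbut-3-yn-2-yloxy)phenyl]-8-(3-methylbut-2-en-1-yl)-2,3-dihydro-4H-chromene-4,7(8H)-dione, both C8 epimers (transient, step 9) | CC(C)=CCC1C(=O)C=CC2=C1O[C@H](c1ccc(OC(C)(C)C#C)cc1O[Si](C)(C)C(C)(C)C)CC2=O | intermediate
16 | (2S)-2-[2-(tert-butyldimethylsilyloxy)-4-(2-methylbut-3-yn-2-yloxy)phenyl]-7-hydroxy-8-(3-methylbut-2-en-1-yl)chroman-4-one (transient, step 9) | CC(C)=CCc1c(O)ccc2c1O[C@H](c1ccc(OC(C)(C)C#C)cc1O[Si](C)(C)C(C)(C)C)CC2=O | intermediate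
17 | ring B C5' allenyl dienone: (2S)-2-[6-(tert-butyldimethylsilyloxy)-3-(3-methylbuta-1,2-dien-1-yl)-4-oxocyclohexa-1,5-dien-1-yl]-7-hydroxy-8-(3-methylbut-2-en-1-yl)chroman-4-one, both C5' epimers (transient, step 9) | CC(C)=CCc1c(O)ccc2c1O[C@H](C1=CC(C=C=C(C)C)C(=O)C=C1O[Si](C)(C)C(C)(C)C)CC2=O | intermediate
18 | (2S)-2-[2-(tert-butyldimethylsilyloxy)-4-hydroxy-5-(3-methylbuta-1,2-dien-1-yl)phenyl]-7-hydroxy-8-(3-methylbut-2-en-1-yl)chroman-4-one (transient, step 9) | CC(C)=CCc1c(O)ccc2c1O[C@H](c1cc(C=C=C(C)C)c(O)cc1O[Si](C)(C)C(C)(C)C)CC2=O | intermediate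
19 | ortho-quinone methide: (2S)-2-[(3Z)-6-(tert-butyldimethylsilyloxy)-3-(3-methylbut-2-en-1-ylidene)-4-oxocyclohexa-1,5-dien-1-yl]-7-hydroxy-8-(3-methylbut-2-en-1-yl)chroman-4-one (transient, step 9) | CC(C)=CCc1c(O)ccc2c1O[C@H](C1=C/C(=C/C=C(C)C)C(=O)C=C1O[Si](C)(C)C(C)(C)C)CC2=O | intermediate
20 | (2S)-2-[7-(tert-butyldimethylsilyloxy)-2,2-dimethyl-2H-chromen-6-yl]-7-hydroxy-8-(3-methylbut-2-en-1-yl)chroman-4-one | CC(C)=CCc1c(O)ccc2c1O[C@H](c1cc3c(cc1O[Si](C)(C)C(C)(C)C)OC(C)(C)C=C3)CC2=O | intermediate
21 | (2S)-7-hydroxy-2-(7-hydroxy-2,2-dimethyl-2H-chromen-6-yl)-8-(3-methylbut-2-en-1-yl)chroman-4-one | CC(C)=CCc1c(O)ccc2c1O[C@H](c1cc3c(cc1O)OC(C)(C)C=C3)CC2=O | target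

**Summary**

Total step count: 10. Longest linear sequence: 8 steps (5 → 21, steps 3 to 10).

Steps most likely to fail:

1. Step 9. At the temperature the propargyl shift needs, the freshly formed prenyl phenol may cyclise onto its own alkene, migration on ring B may partly go to C3', or C2 may erode by thermal ring opening. The fallback splits the cascade and replaces the thermal propargyl shift by π-acid catalysis. It sets out from 14: heating in toluene at 110 °C should rearrange only the dimethylallyl ether, and the resulting (2S)-7-hydroxy-8-prenyl propargyl ether 16 is isolated. Its aryl propargyl ether is then closed to the chromene at 20 °C by gold-catalysed 6-endo hydroarylation (Ph3PAuNTf2, CH2Cl2), an electrophilic ring closure that also prefers the open C5' para to the silyloxy group. This comes back to the route at 20.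

2. Step 7. Transfer of the ortho-silyloxy aryl group to rhodium and its insertion may be slow, so that protodeboronation takes over, or facial selectivity may be insufficient. The fallback separates bond formation from stereocontrol. It sets out from 4 and 12: the more active achiral catalyst [Rh(OH)(cod)]2 (dioxane/H2O, 40 °C) should give the racemic flavanone F1 (racemic 13). Its (2R) antipode is then removed by transfer-hydrogenative kinetic resolution, using the antipode of RhCl(Cp*)(TsDPEN) that reduces the (2R)-ketone, with HCO2H/Et3N in EtOAc. This converts the unwanted enantiomer into the (2R,4R)-cis-flavan-4-ol F2, which is separated by chromatography, and leaves (2S)-13, where the route is rejoined.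

3. Step 3. Alkylation may occur at the hydroxyl next to bromine or at both hydroxyls. The fallback fixes the oxygen pattern before bromine is introduced. It sets out from 2, which is combined with purchased 3-hydroxyphenyl benzoate F3 under the copper-catalysed conditions of step 1 to give 3-(2-methylbut-3-yn-2-yloxy)phenyl benzoate F4. Methanolysis (K2CO3 cat., MeOH) frees 3-(2-methylbut-3-yn-2-yloxy)phenol F5. Amine-catalysed bromination (NBS, iPr2NH cat., CH2Cl2, 0 °C) then takes place ortho to the hydroxyl and para to the ether, which returns to the route at 6.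

**Further compounds**

F0 | step 9 | none | none
F1 | step 7 | racemic 2-{2-(tert-butyldimethylsilyloxy)-4-[2-methyl-4-(trimethylsilyl)but-3-yn-2-yloxy]phenyl}-7-(2-methylbut-3-en-2-yloxy)chroman-4-one | C=CC(C)(C)Oc1ccc2c(c1)OC(c1ccc(OC(C)(C)C#C[Si](C)(C)C)cc1O[Si](C)(C)C(C)(C)C)CC2=O
F2 | step 7 | (2R,4R)-2-{2-(tert-butyldimethylsilyloxy)-4-[2-methyl-4-(trimethylsilyl)but-3-yn-2-yloxy]phenyl}-7-(2-methylbut-3-en-2-yloxy)chroman-4-ol | C=CC(C)(C)Oc1ccc2c(c1)O[C@@H](c1ccc(OC(C)(C)C#C[Si](C)(C)C)cc1O[Si](C)(C)C(C)(C)C)C[C@H]2O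
F3 | step 3 | 3-hydroxyphenyl benzoate | O=C(Oc1cccc(O)c1)c1ccccc1
F4 | step 3 | 3-(2-methylbut-3-yn-2-yloxy)phenyl benzoate | C#CC(C)(C)Oc1cccc(OC(=O)c2ccccc2)c1
F5 | step 3 | 3-(2-methylbut-3-yn-2-yloxy)phenol | C#CC(C)(C)Oc1cccc(O)c1
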